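**Plan**
Numbering: decalin C1–C10 (ring A = C1–C5, C10 with C3=O and the ester chain on C4; ring B = C5–C10); C11 = methyl carbon on C8; ArCH2 = (2,5-dimethoxy-3-methylphenyl)methyl; β = face of the C5 methyl.
Enabling feature: on ring B the C5–C4 bond and C11 are 1,4-cis, so a C4=C11 double bond makes ring B the boat of a bicyclo[2.2.2]oct-5-en-2-one (C10 = ketone), which is the adduct of ethylene (C6–C7) with a 6,6-disubstituted cyclohexa-2,4-dienone.
Retrosynthesis cuts, in order: aryl O–CH3; C11–H (back to CH2I, CH2OH, CHO, vinyl); C4–CH2 of the ester chain (Michael); C3=C4 with C4=C11 restored (ring-rearrangement metathesis); C1–C2 and C10–H (hydroboration/alkylation of a C10 methylidene); C5–C6 and C7–C8 (Diels–Alder); then isopropenyl, C9–CH2Ar and C9–CH3 of a carvone.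
Forward: the carvone ring supplies C10, C5, C4, C11, C8 and C9 and receives the arylmethyl bromide at C9; ring B arises by cycloaddition of ethylene; ring A arises when one metathesis opens the C4=C11 bridge and closes C3=C4.
Stereochemistry: C9 from (R)-carvone (alkylation anti to isopropenyl, which is then excised); C5 and C8 from the face of the cycloaddition and the bridge; C10 from hydroboration on the etheno face; C4 by equilibration.

Key step: step 8

Remark: (R)-(−)-carvone, 4-methoxy-2-methylphenol and the reagents named are taken as commercial.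

Step 1
Reactants: 1 4-methoxy-2-methylphenol
Product: 2 2-hydroxy-5-methoxy-3-methylbenzaldehyde
Conditions: (CH2O)n, MgCl2, Et3N, MeCN, reflux; aq. HCl
Reagents that add atoms: paraformaldehyde (as formaldehyde), C=O
Why: Ortho-selective formylation of the magnesium phenoxide should place the formyl group at the only free ortho position, a second formaldehyde acting as hydride acceptor.

Step 2
Reactants: 2 2-hydroxy-5-methoxy-3-methylbenzaldehyde
Product: 3 2,5-dimethoxy-3-methylbenzaldehyde
Conditions: MeI, K2CO3, DMF, rt
Reagents that add atoms: iodomethane, CI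
Why: Williamson O-methylation of the phenoxide should be clean because no other acidic site is present.

Step 3
Reactants: 3 2,5-dimethoxy-3-methylbenzaldehyde
Product: 4 (2,5-dimethoxy-3-methylphenyl)methanol
Conditions: NaBH4, MeOH, 0 °C
Reagents that add atoms: none
Why: Borohydride reduction of the aldehyde should give the benzylic alcohol.

Step 4
Reactants: 4 (2,5-dimethoxy-3-methylphenyl)methanol
Product: 5 1-(bromomethyl)-2,5-dimethoxy-3-methylbenzene
Conditions: PBr3, Et2O, 0 °C
Reagents that add atoms: phosphorus tribromide, BrP(Br)Br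
Why: Bromide displacement of the activated phosphite ester (SN2) should give the benzylic bromide, to be used fresh.

Step 5
Reactants: 6 (R)-(−)-carvone
Product: 8 (5R,6S)-2,6-dimethyl-5-(prop-1-en-2-yl)cyclohex-2-en-1-one, via lithium dienolate 7 (not isolated)
Conditions: LiN(iPr)2, THF, −78 °C; MeI, −78 → 0 °C
Reagents that add atoms: iodomethane, CI
Why: Kinetic deprotonation at C6 gives the cross-conjugated dienolate, whose C-methylation is a standard enolate alkylation; the new C6 center (expected mainly trans to isopropenyl) is planarized again in step 6.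

Step 6
Reactants: 8 (5R,6S)-2,6-dimethyl-5-(prop-1-en-2-yl)cyclohex-2-en-1-one; 5 1-(bromomethyl)-2,5-dimethoxy-3-methylbenzene
Product: 10 (5S,6S)-6-(ArCH2)-2,6-dimethyl-5-(prop-1-en-2-yl)cyclohex-2-en-1-one, via lithium dienolate 9 (not isolated)
Conditions: LiN(iPr)2, THF, −78 °C; 5, DMPU, −78 → 0 °C
Reagents that add atoms: none
Why: Enolate alkylation with the reactive benzylic bromide should create the quaternary center with the arylmethyl group entering anti to the neighbouring isopropenyl group (1,2-induction by the carvone stereocenter), so that methyl is cis and arylmethyl trans to isopropenyl.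

Step 7
Reactants: 10 (5S,6S)-6-(ArCH2)-2,6-dimethyl-5-(prop-1-en-2-yl)cyclohex-2-en-1-one
Product: 12 (6S)-6-(ArCH2)-2,6-dimethylcyclohexa-2,4-dien-1-one, via methoxy hydroperoxide 11 (not isolated)
Conditions: O3, CH2Cl2–MeOH, −78 °C (Sudan Red 7B end point); then FeSO4·7H2O, Cu(OAc)2·H2O, −78 °C → rt
Reagents that add atoms: none
Why: Ozonolysis of the electron-rich isopropenyl group in methanol gives the α-methoxy hydroperoxide, divalent iron turns it into an alkoxy radical that loses methyl acetate by β-scission, and divalent copper oxidizes the ring radical to the alkene, which can only form toward C4 because C6 is quaternary (dealkenylative radical fragmentation), the quaternary stereocenter staying untouched.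

Step 8
Reactants: 12 (6S)-6-(ArCH2)-2,6-dimethylcyclohexa-2,4-dien-1-one
Product: 13 (1S,3S,4R)-3-(ArCH2)-1,3-dimethylbicyclo[2.2.2]oct-5-en-2-one
Conditions: C2H4 (50 bar), toluene, BHT (trace), 140 °C, autoclave
Reagents that add atoms: ethylene, C=C
Why: A thermal, concerted [4+2] cycloaddition (Diels–Alder reaction) joins ethylene to the two termini of the ring-locked s-cis diene of the linearly conjugated dienone, which cannot tautomerize to a phenol because C6 is quaternary, so both new sigma bonds (C5–C6 and C7–C8 of the target) form in one event. The closest known reaction type is the Diels–Alder reaction of 6,6-disubstituted cyclohexa-2,4-dienones (masked ortho-benzoquinones and related dienones) with alkenes to give bicyclo[2.2.2]oct-5-en-2-ones. The ring closed is the future ring B, formed suprafacially by intermolecular [4+2] closure as a boat that the old C3=C4 unit of the dienone (C4=C11 of the target) bridges. The two new stereocenters are the bridgeheads C5 and C8: the bridge fixes their mutual relation, and their relation to C9 follows from approach of ethylene to the diene face that carries the C9 methyl, anti to the larger arylmethyl group. Only π-facial selectivity is needed, since ethylene is symmetrical and poses no regiochemical or endo/exo question; it rests on the size difference of the two substituents at the carvone-derived quaternary center, while the 2-methyl group slows dienone dimerization.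

Step 9
Reactants: 13 (1S,3S,4R)-3-(ArCH2)-1,3-dimethylbicyclo[2.2.2]oct-5-en-2-one
Product: 14 3-(ArCH2)-1,3-dimethyl-2-methylidenebicyclo[2.2.2]oct-5-ene
Conditions: Ph3PCH3Br, KOtBu, toluene, 110 °C
Reagents that add atoms: methyltriphenylphosphonium bromide, C[P+](c1ccccc1)(c1ccccc1)c1ccccc1.[Br-]
Why: Wittig methylenation under forcing conditions should convert the hindered ketone, which has no α-hydrogen and cannot enolize, into the exocyclic alkene.

Step 10
Reactants: 14 3-(ArCH2)-1,3-dimethyl-2-methylidenebicyclo[2.2.2]oct-5-ene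
Product: 16 4-[3-(ArCH2)-1,3-dimethylbicyclo[2.2.2]oct-5-en-2-yl]butan-2-one, via alkylborane 15 (not isolated)
Conditions: 9-BBN, THF, 0 → 60 °C; then bromoacetone, potassium 2,6-di-tert-butylphenoxide, THF, 0 °C → rt
Reagents that add atoms: bromoacetone, CC(=O)CBr
Why: Hydroboration should occur at the 1,1-disubstituted methylidene (far faster with 9-BBN than at the internal cis-alkene), with boron on the terminal carbon and hydrogen delivered to C10 from the face syn to the etheno bridge because the inward hydrogen of the ethano bridge screens the other face, and the B-alkyl-9-BBN then alkylates the bromoacetone enolate by ate-complex formation and 1,2-migration with loss of bromide (α-alkylation of an α-halo ketone by an organoborane).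

Step 11
Reactants: 16 4-[3-(ArCH2)-1,3-dimethylbicyclo[2.2.2]oct-5-en-2-yl]butan-2-one
Product: 18 triethylsilyl enol ether of 16 at the methyl terminus, via lithium enolate 17 (not isolated)
Conditions: LiN(iPr)2, THF, −78 °C; Et3SiCl, −78 → 0 °C
Reagents that add atoms: chlorotriethylsilane, CC[Si](Cl)(CC)CC
Why: Kinetic deprotonation of the methyl ketone at the methyl group followed by O-silylation should give the 2-silyloxy-1-alkene regioisomer.

Step 12
Reactants: 18 triethylsilyl enol ether of 16 at the methyl terminus
Product: 19 trans-fused ring-A triethylsilyl enol ether (C3–OSiEt3, C3=C4) carrying 5β-methyl, 9β-methyl, 9α-ArCH2, 8α-vinyl and 10α-H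
Conditions: second-generation Grubbs catalyst RuCl2(=CHPh)(H2IMes)(PCy3) (cat.), C2H4 (1 atm), toluene, 80 °C
Reagents that add atoms: none
Why: In this ring-rearrangement metathesis (ring-opening then ring-closing olefin metathesis, a net isomerization) a ruthenium methylidene should open the etheno bridge C4=C11 with release of the boat strain, and the alkylidene at C4 should close onto the 1,1-disubstituted silyl enol ether to give the six-membered cyclic enol ether, leaving C11 as a vinyl group on C8 and a trans ring fusion already fixed at C5 and C10.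

Step 13
Reactants: 19 trans-fused ring-A triethylsilyl enol ether
Product: 21 methyl 3-(decalin-4-yl)propanoate with C3 ketone, 4β chain, 5β-methyl, 9β-methyl, 9α-ArCH2, 8α-vinyl and 10α-H, via lithium enolate 20 (not isolated)
Conditions: MeLi, THF, 0 °C; methyl acrylate, −78 °C; NH4Cl; then NaOMe (cat.), MeOH, rt
Reagents that add atoms: methyl acrylate, C=CC(=O)OC
Why: Cleavage of the Si–O bond by MeLi gives the regiodefined C3–C4 lithium enolate, whose Michael addition to methyl acrylate attaches the ester chain at C4 only, and base equilibration of this α-stereocenter should favour the equatorial chain cis to the C5 methyl.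

Step 14
Reactants: 21 keto ester with 8α-vinyl group
Product: 23 keto ester with 8α-hydroxymethyl group, via aldehyde 22 (not isolated)
Conditions: O3, CH2Cl2–MeOH, −78 °C (Sudan Red 7B end point); Me2S; then NaBH4 (1 equiv), −78 °C
Reagents that add atoms: ozone, [O-][O+]=O
Why: Ozonolysis cleaves the only alkene, and low-temperature borohydride reduction should take the aldehyde, which is far more reactive than the α-branched ring ketone, to the primary alcohol before the C8 center next to the formyl group can epimerize.

Step 15
Reactants: 23 keto ester with 8α-hydroxymethyl group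
Product: 24 keto ester with 8α-iodomethyl group
Conditions: PPh3, I2, imidazole, toluene, 60 °C
Reagents that add atoms: iodine, II
Why: Appel-type iodination (alkoxyphosphonium displaced by iodide) suits the β-branched primary alcohol and leaves ketone and ester untouched.

Step 16
Reactants: 24 keto ester with 8α-iodomethyl group
Product: 25 dimethyl ether of the target
Conditions: Bu3SnH, AIBN (cat.), toluene, 80 °C
Reagents that add atoms: none
Why: Radical chain dehalogenation replaces iodine by hydrogen and so completes the C8 methyl group without touching the C8 stereocenter, the ketone or the ester.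

Step 17
Reactants: 25 dimethyl ether of the target
Product: 27 target hydroquinone CNP0535359.1, via quinone 26 (not isolated)
Conditions: (NH4)2Ce(NO3)6, MeCN–H2O, 0 °C; then aq. Na2S2O4, EtOAc, rt
Reagents that add atoms: water, O
Why: Oxidative demethylation of the 1,4-dimethoxyarene by tetravalent cerium should give the para-quinone, with water supplying the quinone oxygens, and dithionite reduction then gives the hydroquinone under conditions that spare the keto ester and the epimerizable C4 center.

**Compound list**
1 | 4-methoxy-2-methylphenol | COc1ccc(O)c(C)c1 | starting material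
2 | 2-hydroxy-5-methoxy-3-methylbenzaldehyde | O=Cc1cc(OC)cc(C)c1O | intermediate
3 | 2,5-dimethoxy-3-methylbenzaldehyde | O=Cc1cc(OC)cc(C)c1OC | intermediate
4 | (2,5-dimethoxy-3-methylphenyl)methanol | OCc1cc(OC)cc(C)c1OC | intermediate
5 | 1-(bromomethyl)-2,5-dimethoxy-3-methylbenzene | BrCc1cc(OC)cc(C)c1OC | intermediate
6 | (R)-(−)-carvone, (5R)-2-methyl-5-(prop-1-en-2-yl)cyclohex-2-en-1-one | O=C1C(C)=CC[C@@H](C(C)=C)C1 | starting material
7 | lithium dienolate of 6 (O–Li on C1, C1=C6) | [Li]OC1=C[C@H](C(C)=C)CC=C1C | intermediate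
8 | (5R,6S)-2,6-dimethyl-5-(prop-1-en-2-yl)cyclohex-2-en-1-one (trans-6-methylcarvone; its 6-epimer is carried along) | O=C1C(C)=CC[C@@H](C(C)=C)[C@@H]1C | intermediate
9 | lithium dienolate of 8 (O–Li on C1, C1=C6) | [Li]OC1=C(C)[C@H](C(C)=C)CC=C1C | intermediate
10 | (5S,6S)-6-[(2,5-dimethoxy-3-methylphenyl)methyl]-2,6-dimethyl-5-(prop-1-en-2-yl)cyclohex-2-en-1-one (arylmethyl trans to isopropenyl) | O=C1C(C)=CC[C@@H](C(C)=C)[C@]1(C)Cc1cc(OC)cc(C)c1OC | intermediate
11 | α-methoxy hydroperoxide of 10 (isopropenyl replaced by 1-hydroperoxy-1-methoxyethyl; ring centers as in 10; both epimers at the peroxy carbon) | O=C1C(C)=CC[C@@H](C(C)(OC)OO)[C@]1(C)Cc1cc(OC)cc(C)c1OC | intermediate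
12 | (6S)-6-[(2,5-dimethoxy-3-methylphenyl)methyl]-2,6-dimethylcyclohexa-2,4-dien-1-one | O=C1C(C)=CC=C[C@]1(C)Cc1cc(OC)cc(C)c1OC | intermediate
13 | (1S,3S,4R)-3-[(2,5-dimethoxy-3-methylphenyl)methyl]-1,3-dimethylbicyclo[2.2.2]oct-5-en-2-one (arylmethyl syn to the etheno bridge, C3 methyl syn to the ethano bridge) | O=C1[C@]2(C)C=C[C@@H](CC2)[C@]1(C)Cc1cc(OC)cc(C)c1OC | intermediate
14 | 3-[(2,5-dimethoxy-3-methylphenyl)methyl]-1,3-dimethyl-2-methylidenebicyclo[2.2.2]oct-5-ene (configuration as in 13) | C=C1[C@]2(C)C=C[C@@H](CC2)[C@]1(C)Cc1cc(OC)cc(C)c1OC | intermediate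
15 | 9-{[3-(arylmethyl)-1,3-dimethylbicyclo[2.2.2]oct-5-en-2-yl]methyl}-9-borabicyclo[3.3.1]nonane (C2–H syn to the etheno bridge) | C(B3C4CCCC3CCC4)[C@H]1[C@]2(C)C=C[C@@H](CC2)[C@]1(C)Cc1cc(OC)cc(C)c1OC | intermediate
16 | 4-[3-(arylmethyl)-1,3-dimethylbicyclo[2.2.2]oct-5-en-2-yl]butan-2-one (side chain syn to the ethano bridge and cis to the C3 methyl) | CC(=O)CC[C@H]1[C@]2(C)C=C[C@@H](CC2)[C@]1(C)Cc1cc(OC)cc(C)c1OC | intermediate
17 | lithium enolate of 16 at the methyl terminus | C=C(O[Li])CC[C@H]1[C@]2(C)C=C[C@@H](CC2)[C@]1(C)Cc1cc(OC)cc(C)c1OC | intermediate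
18 | triethylsilyl enol ether of 16 at the methyl terminus (2-silyloxybut-1-ene chain) | C=C(O[Si](CC)(CC)CC)CC[C@H]1[C@]2(C)C=C[C@@H](CC2)[C@]1(C)Cc1cc(OC)cc(C)c1OC | intermediate
19 | trans-fused decalin, ring-A triethylsilyl enol ether (C3–OSiEt3, C3=C4), 5β-methyl, 9β-methyl, 9α-arylmethyl, 8α-vinyl, 10α-H | C1=C(O[Si](CC)(CC)CC)CC[C@H]2[C@@]1(C)CC[C@H](C=C)[C@]2(C)Cc1cc(OC)cc(C)c1OC | intermediate
20 | lithium enolate corresponding to 19 (C3–OLi, C3=C4) | C1=C(O[Li])CC[C@H]2[C@@]1(C)CC[C@H](C=C)[C@]2(C)Cc1cc(OC)cc(C)c1OC | intermediate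
21 | methyl 3-(trans-decalin-4-yl)propanoate with C3 ketone, 4β chain, 5β-methyl, 9β-methyl, 9α-arylmethyl, 8α-vinyl, 10α-H | COC(=O)CC[C@@H]1C(=O)CC[C@H]2[C@@]1(C)CC[C@H](C=C)[C@]2(C)Cc1cc(OC)cc(C)c1OC | intermediate
22 | 8α-formyl analogue of 21 | COC(=O)CC[C@@H]1C(=O)CC[C@H]2[C@@]1(C)CC[C@H](C=O)[C@]2(C)Cc1cc(OC)cc(C)c1OC | intermediate
23 | 8α-hydroxymethyl analogue of 21 | COC(=O)CC[C@@H]1C(=O)CC[C@H]2[C@@]1(C)CC[C@H](CO)[C@]2(C)Cc1cc(OC)cc(C)c1OC | intermediate
24 | 8α-iodomethyl analogue of 21 | COC(=O)CC[C@@H]1C(=O)CC[C@H]2[C@@]1(C)CC[C@H](CI)[C@]2(C)Cc1cc(OC)cc(C)c1OC | intermediate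
25 | dimethyl ether of the target (8α-methyl, aryl = 2,5-dimethoxy-3-methylphenyl) | COC(=O)CC[C@@H]1C(=O)CC[C@H]2[C@@]1(C)CC[C@H](C)[C@]2(C)Cc1cc(OC)cc(C)c1OC | intermediate
26 | para-quinone of the target (2-methyl-1,4-benzoquinon-6-ylmethyl on C9) | COC(=O)CC[C@@H]1C(=O)CC[C@H]2[C@@]1(C)CC[C@H](C)[C@]2(C)CC1=CC(=O)C=C(C)C1=O | intermediate
27 | CNP0535359.1: methyl 3-(trans-decalin-4-yl)propanoate with C3 ketone, 4β chain, 5β-methyl, 8α-methyl, 9β-methyl, 9α-[(2,5-dihydroxy-3-methylphenyl)methyl], 10α-H | COC(=O)CC[C@@H]1C(=O)CC[C@H]2[C@@]1(C)CC[C@H](C)[C@]2(C)Cc1cc(O)cc(C)c1O | target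

**Step count and risks**
Total steps: 17. Longest linear sequence: 16 steps (steps 1–4 and 6–17, from 4-methoxy-2-methylphenol); 13 steps from (R)-carvone.

Most likely to fail, in this order:

Step 12. Opening of the only moderately strained bicyclo[2.2.2]octene may be slower than catalyst decay, and binding of the ruthenium carbene to the enol ether may stall turnover. The fallback sets out from 16 and separates ring opening from ring closure by oxidative cleavage and olefination. Ozonolysis of the etheno bridge (O3, CH2Cl2–MeOH, −78 °C; Me2S) should give the keto dialdehyde F1. Wittig methylenation of the two aldehydes, which react faster than the methyl ketone (Ph3P=CH2, THF, −78 → 0 °C), should give the divinyl ketone F2. Kinetic silylation (LiN(iPr)2, Et3SiCl, THF, −78 °C) should give the silyl enol ether F3. Plain ring-closing metathesis of F3 (second-generation Grubbs catalyst, CH2Cl2, 40 °C) should close the six-membered ring onto the C4 vinyl group in preference to the seven-membered ring onto the C11 vinyl group, and comes back to the route at 19.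

Step 8. Cycloaddition with unactivated ethylene may be slow enough for dienone dimerization or benzyl migration to compete, and so small a dienophile may discriminate poorly between the two diene faces. The fallback sets out from 12 and uses phenyl vinyl sulfone (toluene, 110 °C) as a larger, activated ethylene equivalent. It should give the phenylsulfonyl adduct F4 (mixture at the sulfonyl-bearing carbon, all converging). Reductive desulfonylation (sodium amalgam Na(Hg), Na2HPO4, MeOH, −20 °C), which the hindered ketone should survive, comes back to the route at 13.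

Step 10. Hydroboration may compete at the etheno bridge, and the hindered alkyl group may fail to migrate from boron to the bromoacetone-derived carbon. The fallback sets out from 14 and builds the chain by olefination. Hydroboration–oxidation (9-BBN, THF; then NaOH, H2O2) should give the primary alcohol F5. Oxidation with Dess–Martin periodinane should give the aldehyde F6. A base-free Wittig reaction with Ph3P=CHC(O)CH3 (toluene, 90 °C), which avoids epimerization at C10, should give the enone F7. Conjugate reduction with [(Ph3P)CuH]6 (benzene, H2O, rt), which spares the isolated etheno bridge, comes back to the route at 16.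

Further compounds
F1 | step 12 | keto dialdehyde: 4-[2,5-diformyl-2,6-dimethyl-6-(arylmethyl)cyclohexyl]butan-2-one, ring-opened 16 with C4 and C11 as cis aldehydes | CC(=O)CC[C@H]1[C@](C)(C=O)CC[C@H](C=O)[C@]1(C)Cc1cc(OC)cc(C)c1OC
F2 | step 12 | divinyl ketone: as F1 with both formyl groups replaced by vinyl | CC(=O)CC[C@H]1[C@](C)(C=C)CC[C@H](C=C)[C@]1(C)Cc1cc(OC)cc(C)c1OC
F3 | step 12 | triethylsilyl enol ether of F2 at the methyl terminus | C=C(O[Si](CC)(CC)CC)CC[C@H]1[C@](C)(C=C)CC[C@H](C=C)[C@]1(C)Cc1cc(OC)cc(C)c1OC
F4 | step 8 | 7-(phenylsulfonyl) derivative of 13 (one regioisomer drawn, sulfonyl carbon undefined) | O=C1[C@]2(C)C=C[C@@H](CC2S(=O)(=O)c2ccccc2)[C@]1(C)Cc1cc(OC)cc(C)c1OC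
F5 | step 10 | [3-(arylmethyl)-1,3-dimethylbicyclo[2.2.2]oct-5-en-2-yl]methanol (C2–H syn to the etheno bridge) | OC[C@H]1[C@]2(C)C=C[C@@H](CC2)[C@]1(C)Cc1cc(OC)cc(C)c1OC
F6 | step 10 | 3-(arylmethyl)-1,3-dimethylbicyclo[2.2.2]oct-5-ene-2-carbaldehyde (same configuration) | O=C[C@H]1[C@]2(C)C=C[C@@H](CC2)[C@]1(C)Cc1cc(OC)cc(C)c1OC
F7 | step 10 | (E)-4-[3-(arylmethyl)-1,3-dimethylbicyclo[2.2.2]oct-5-en-2-yl]but-3-en-2-one | CC(=O)/C=C/[C@H]1[C@]2(C)C=C[C@@H](CC2)[C@]1(C)Cc1cc(OC)cc(C)c1OC
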